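The elm run levels off lower than the birch run, at 50 % of product against 77 %, with the same substrate charged.

| flask | substrate | salt in the second phase | spent carrier | remark | time | volume of the second phase over the first |
|---|---|---|---|---|---|---|
| elm | 0.050 M | 0.025 M | 2.5 mM | run made earlier |  |  |
| birch | 0.050 M | 0.038 M | 2.5 mM | run made earlier |  |  |
| flask | 0.050 M | 0.0500 M | 2.5 mM |  | 4.0 h | 1.0 |

| run | time / h | product / % | crystals / % | substrate / % |
|---|---|---|---|---|
| elm | 0.133 | 20 | 0 | 76 |
| elm | 0.333 | 37 | 2 | 62 |
| elm | 0.667 | 44 | 0 | 53 |
| elm | 1.00 | 49 | 3 | 51 |
| elm | 1.33 | 49 | 0 | 49 |
| elm | 2.00 | 50 | 0 | 51 |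
| elm | 2.50 | 50 | 0 | 50 |
| birch | 0.200 | 37 | 0 | 62 |
| birch | 0.333 | 52 | 4 | 51 |
| birch | 0.417 | 57 | 1 | 47 |
| birch | 0.667 | 65 | 1 | 38 |
| birch | 1.00 | 73 | 0 | 29 |
| birch | 1.50 | 74 | 0 | 24 |
| birch | 2.50 | 77 | 0 | 25 |

(scatter of a reading: 2 percentage points)

- amounts and yields of product count crystals too
- charges count per volume of the first phase; a concentration in a rate is the amount of a species over the volume of its own phase; every rate counts per litre of the first phase
- given per volume of solution although it is solid: crystals
- the earlier runs hold the two phases in the same ratio of volumes as the flask asked about

- how much product and crystals together there is at 4.0 h, in percent of the substrate charged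
- concentration of product in solution at 4.0 h, in percent of saturation

*What differs between the two runs?* The salt in the second phase, 0.025 M against 0.038 M, and in both runs it is charged in the smaller amount. So write its balance, as the limiting reagent: if one salt spent gives one product, yield stops at the ratio c(salt in the second phase)/c(substrate). For the flask this ratio is 100 %.

*Give it a name.* The salt ceiling: the percent of the substrate charged that the salt charged can turn into product.

*Does it hold?* It gives 50.0 % for elm and 76.0 % for birch, and each last reading lies within the scatter of 2 percentage points.

*A ceiling is not an arrival. Is the flask there at 4.0 h?* I think not quite. With equal charges in the flask, substrate and salt thin out together, so I expect the last stretch to be slow and the yield to stay somewhat under the ceiling.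

*And the solution?* Here the readings are weak. Birch shows no steady crystals at a last reading of about 0.0385 M of product, and that reading carries a scatter of 2 points, so saturation lies somewhere near it or above it: a rough lower mark, not a value. The flask's ceiling corresponds to 0.0500 M, so the flask may reach saturation.

The forecast gives 94 % and 90 % of saturation, on this ground: “salt is the limiting reagent and the reaction runs essentially to completion”.

The flask gives 96.6 % at 4.0 h, with the solution at 100 % of saturation.

    substrate + fresh carrier → product + spent carrier (k = 1.30 M⁻¹ s⁻¹)
    crystals ⇌ product, rate k2*(cs2 - [product]) while solid is left; crystals form when [product] > cs2 (solubility = 38.0 mM, k = 0.00350 s⁻¹)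
    spent carrier + salt in the second phase ⇌ fresh carrier + spent salt in the second phase (K = 0.710, k = 0.600 M⁻¹ s⁻¹)

Crystals in the flask then hold 20.5 % of the substrate charged, and they are counted in the product. The flask stands 3.4 points under its salt ceiling of 100 %, with 3.3 % of the salt still in the second phase. The neighbour flask with 0.20 M of substrate has a salt ceiling of 25.0 %. It gives 25.0 %, its salt in the second phase stands at 0 %, and 75.0 % of its substrate remains.

The earlier runs and the new flask are calculated with constants of no real substance; noise was put on by code.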